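**Strategy.** The cyclohexane of this elemanolide (C5–C10, elemane numbering) is not made from a cyclohexane of the same atoms. The C8 oxygen and the C4=C3 methylene on C5 are 1,5-related through C9–C10, a 3-oxy-1,5-diene retron. Addition of a (Z)-isoprenyl-lithium to the ketone of a 3-methylcyclohex-3-enone (ring C3–C4=C5–C6–C7–C8, bearing the C6 oxygen and the C7 propanoate arm) forms C8–C9. The carbinolate then undergoes an anionic oxy-Cope shift that forms C5–C10, cleaves C3–C8, transposes the ring, sets quaternary C10 (methyl, vinyl) and C5, and releases the isopropenyl group. The precursor comes from an Evans aldol and ring-closing metathesis.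

Key step: step 11

Numbering used below (elemane numbering): ring C5–C6–C7–C8–C9–C10; C1=C2 vinyl and C14 methyl on C10; C4 (with the C3 methylene and C15) on C5; C11 (C13 methyl, C12 carbonyl) on C7.

Assumption on the chemistry: (S)-methylsuccinic anhydride 2 is bought as such (otherwise it is one dehydration step from (S)-methylsuccinic acid).

Step 1
Reactants: 1 (4S)-4-benzyl-1,3-oxazolidin-2-one; 2 (S)-methylsuccinic anhydride [(3S)-3-methyloxolane-2,5-dione]
Product: 4 (2S)-4-[(4S)-4-benzyl-2-oxo-1,3-oxazolidin-3-yl]-2-methyl-4-oxobutanoic acid, via lithium oxazolidinide 3 (not isolated)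
Conditions: n-BuLi, THF, −78 °C; then 2, −78 → 0 °C; aq. HCl
Reagents that add atoms: none
Why: N-acylation of the lithiated oxazolidinone by ring opening of the anhydride, which should occur at the less hindered carbonyl remote from the methyl-bearing carbon, so that the (S)-centre (later C11) is untouched and ends next to the free acid.

Step 2
Reactants: 4 (2S)-4-[(4S)-4-benzyl-2-oxo-1,3-oxazolidin-3-yl]-2-methyl-4-oxobutanoic acid
Product: 5 tert-butyl (2S)-4-[(4S)-4-benzyl-2-oxo-1,3-oxazolidin-3-yl]-2-methyl-4-oxobutanoate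
Conditions: tert-butyl 2,2,2-trichloroacetimidate, BF3·OEt2 (cat.), CH2Cl2/cyclohexane, 25 °C
Reagents that add atoms: tert-butyl 2,2,2-trichloroacetimidate, CC(C)(C)OC(=N)C(Cl)(Cl)Cl
Why: acid-catalysed imidate esterification should give the hindered tert-butyl ester, chosen because it has to withstand the Grignard reagent of step 6 and the alkoxides of step 11.

Step 3
Reactants: 5 tert-butyl (2S)-4-[(4S)-4-benzyl-2-oxo-1,3-oxazolidin-3-yl]-2-methyl-4-oxobutanoate; 6 acrolein
Product: 8 tert-butyl (2S,3S,4R)-3-{[(4S)-4-benzyl-2-oxo-1,3-oxazolidin-3-yl]carbonyl}-4-hydroxy-2-methylhex-5-enoate, via dibutylboron enolate 7 (not isolated)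
Conditions: Bu2BOTf, i-Pr2NEt, CH2Cl2, −78 → 0 °C; 6, −78 → 0 °C; pH 7 buffer, MeOH, H2O2
Reagents that add atoms: none
Why: Evans syn-aldol reaction in which the (Z)-boron enolate adds to acrolein through a closed chair transition state, the (S)-benzyl auxiliary setting C7 (S) and C6 (R), that is the trans C6–O/C7–C11 relationship of the later lactone.

Step 4
Reactants: 8 tert-butyl (2S,3S,4R)-3-{[(4S)-4-benzyl-2-oxo-1,3-oxazolidin-3-yl]carbonyl}-4-hydroxy-2-methylhex-5-enoate
Product: 9 tert-butyl (2S,3S,4R)-4-hydroxy-3-[methoxy(methyl)carbamoyl]-2-methylhex-5-enoate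
Conditions: MeNHOMe·HCl, AlMe3, CH2Cl2, −15 → 0 °C
Reagents that add atoms: N,O-dimethylhydroxylamine hydrochloride, CNOC.Cl
Why: hydroxyl-assisted aminolysis of the imide by the aluminium amide should give the Weinreb amide and return the auxiliary, while the tert-butyl ester is too hindered to react.

Step 5
Reactants: 9 tert-butyl (2S,3S,4R)-4-hydroxy-3-[methoxy(methyl)carbamoyl]-2-methylhex-5-enoate
Product: 10 tert-butyl (2S,3S,4R)-4-{[tert-butyl(dimethyl)silyl]oxy}-3-[methoxy(methyl)carbamoyl]-2-methylhex-5-enoate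
Conditions: TBSOTf, 2,6-lutidine, CH2Cl2, −78 °C
Reagents that add atoms: tert-butyldimethylsilyl triflate, CC(C)(C)[Si](C)(C)OS(=O)(=O)C(F)(F)F
Why: silyl ether formation at low temperature protects the C6 hydroxyl as a poor leaving group, so that the later β-silyloxy ketone resists elimination.

Step 6
Reactants: 10 tert-butyl (2S,3S,4R)-4-{[tert-butyl(dimethyl)silyl]oxy}-3-[methoxy(methyl)carbamoyl]-2-methylhex-5-enoate; 11 2-methylallylmagnesium chloride
Product: 12 tert-butyl (2S,3S,4R)-4-{[tert-butyl(dimethyl)silyl]oxy}-2-methyl-3-(3-methylbut-3-enoyl)hex-5-enoate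
Conditions: THF, −78 → −30 °C; aq. NH4Cl at −30 °C
Reagents that add atoms: none
Why: Grignard addition to a Weinreb amide stops at the chelated tetrahedral intermediate and should release the β,γ-unsaturated ketone only on cold, neutral quench, which keeps the alkene out of conjugation and C7 unepimerised.

Step 7
Reactants: 12 tert-butyl (2S,3S,4R)-4-{[tert-butyl(dimethyl)silyl]oxy}-2-methyl-3-(3-methylbut-3-enoyl)hex-5-enoate
Product: 13 tert-butyl (2S)-2-[(1S,2R)-2-{[tert-butyl(dimethyl)silyl]oxy}-4-methyl-6-oxocyclohex-3-en-1-yl]propanoate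
Conditions: second-generation Grubbs catalyst (5 mol %), 1,4-benzoquinone (10 mol %), CH2Cl2 (dilute), 40 °C
Reagents that add atoms: none
Why: ring-closing metathesis between the vinyl and 2-methylallyl groups should close the six-membered ring C3–C4=C5–C6–C7–C8 with loss of ethene, under neutral conditions that leave the base-sensitive β,γ-unsaturated β'-silyloxy ketone intact.

Step 8
Reactants: 14 prop-2-yn-1-ol
Product: 16 (2Z)-3-iodo-2-methylprop-2-en-1-ol, via alkenylmagnesium bromide 15 (not isolated)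
Conditions: MeMgBr, CuI (cat.), Et2O, −10 → 25 °C; then I2, −40 → 0 °C; H2O
Reagents that add atoms: methylmagnesium bromide, C[Mg]Br; iodine, II
Why: copper-catalysed carbomagnesiation of the propargylic alkoxide proceeds by anti addition through a five-membered magnesium chelate, and iodinolysis with retention should give the iodide with iodine cis to the CH2OH group.

Step 9
Reactants: 16 (2Z)-3-iodo-2-methylprop-2-en-1-ol
Product: 17 (2Z)-3-iodo-2-methylprop-2-enal
Conditions: MnO2, CH2Cl2, 25 °C, dark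
Reagents that add atoms: none
Why: MnO2 oxidation is selective for the allylic alcohol and, being neutral, should leave the (Z)-vinyl iodide geometry unchanged.

Step 10
Reactants: 17 (2Z)-3-iodo-2-methylprop-2-enal
Product: 18 (1Z)-1-iodo-2-methylbuta-1,3-diene
Conditions: Ph3PCH3Br, KOt-Bu, Et2O, 0 °C
Reagents that add atoms: methyltriphenylphosphonium bromide, C[P+](c1ccccc1)(c1ccccc1)c1ccccc1.[Br-]
Why: Wittig methylenation of the aldehyde should give the isoprene-derived dienyl iodide without touching the trisubstituted C=C, so that iodine stays cis to the new vinyl group.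

Step 11
Reactants: 13 tert-butyl (2S)-2-[(1S,2R)-2-{[tert-butyl(dimethyl)silyl]oxy}-4-methyl-6-oxocyclohex-3-en-1-yl]propanoate; 18 (1Z)-1-iodo-2-methylbuta-1,3-diene
Product: 22 tert-butyl (2S)-2-[(1S,2R,3S,4S)-2-{[tert-butyl(dimethyl)silyl]oxy}-4-ethenyl-4-methyl-6-oxo-3-(prop-1-en-2-yl)cyclohexyl]propanoate, via dienyllithium 19 (not isolated), via lithium carbinolate 20 (not isolated), via potassium enolate 21 (not isolated)
Conditions: 18, t-BuLi (2 equiv), Et2O, −78 °C; 13, THF, −78 °C; then KOt-Bu, 18-crown-6, −78 → 0 °C; aq. NH4Cl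
Reagents that add atoms: none
Why: Iodine–lithium exchange gives the configurationally stable (Z)-dienyllithium 19, which should add to the ketone of 13 at −78 °C from the face anti to the branched C7 arm (1,2-induction), forming C8–C9 and carbinolate 20 with the dienyl group cis to the C6 silyl ether; exchange to the crown-separated potassium alkoxide then triggers the anionic oxy-Cope rearrangement, a [3,3]-sigmatropic shift of the 3-oxido-1,5-diene C10=C9–C8(O−)–C3–C4=C5 that forms C5–C10, breaks C3–C8 and gives enolate 21, protonated to 22 on work-up. The closest known reaction type is the tandem alkenyl-metal addition/anionic oxy-Cope rearrangement of β,γ-unsaturated ketones, including the boat-restricted cases in which the ring alkene lies para to the carbinol carbon. The new ring C5–C10–C9–C8–C7–C6 is closed by the C5–C10 σ-bond of the suprafacial shift through a boat-like six-centre transition state in which C8 and C5 stay tied by C7–C6, the old ring being opened in the same event, and six-membered closure should outrun the eight-membered [1,3] alternative. C5 is set by bond formation on the ring face that carries the dienyl group, which places C4 trans to the C6 oxygen, and C10 is set by the (Z)-geometry of the nucleophile, whose outward methyl ends cis to C4 and whose inward vinyl ends trans to it. The step needs 1,2-addition over enolisation of the doubly activated C3 methylene, facial control in the addition and rearrangement over fragmentation. These should be secured by the modest basicity of the sp2 organolithium at low temperature, by the size of the C7 arm, and by the fact that only the carbinolate with the dienyl group trans to that arm reaches the boat without eclipsing it.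

Step 12
Reactants: 22 tert-butyl (2S)-2-[(1S,2R,3S,4S)-2-{[tert-butyl(dimethyl)silyl]oxy}-4-ethenyl-4-methyl-6-oxo-3-(prop-1-en-2-yl)cyclohexyl]propanoate
Product: 23 tert-butyl (2S)-2-[(1R,2R,3S,4S,6S)-2-{[tert-butyl(dimethyl)silyl]oxy}-4-ethenyl-6-hydroxy-4-methyl-3-(prop-1-en-2-yl)cyclohexyl]propanoate
Conditions: Li, liq. NH3, THF, t-BuOH, −78 °C; NH4Cl
Reagents that add atoms: none
Why: dissolving-metal reduction of the hindered ketone should give the thermodynamically preferred equatorial 8α-alcohol (trans to the C7 arm), whereas hydride reagents would be deflected to the other face by the axial C10 methyl; isolated alkenes, the silyl ether and the tert-butyl ester should survive the short exposure.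

Step 13
Reactants: 24 methyl (2R)-3-hydroxy-2-methylpropanoate
Product: 25 methyl (2R)-3-{[tert-butyl(dimethyl)silyl]oxy}-2-methylpropanoate
Conditions: TBSCl, imidazole, CH2Cl2, 25 °C
Reagents that add atoms: tert-butyldimethylsilyl chloride, CC(C)(C)[Si](C)(C)Cl
Why: standard silylation of the primary alcohol, which does not touch the stereocentre.

Step 14
Reactants: 25 methyl (2R)-3-{[tert-butyl(dimethyl)silyl]oxy}-2-methylpropanoate
Product: 26 (2R)-3-{[tert-butyl(dimethyl)silyl]oxy}-2-methylpropanoic acid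
Conditions: LiOH, THF/H2O, 0 °C; dilute HCl to pH 4
Reagents that add atoms: lithium hydroxide, [Li+].[OH-]
Why: mild saponification should give the acid without epimerising the α-centre or cleaving the silyl ether.

Step 15
Reactants: 23 tert-butyl (2S)-2-[(1R,2R,3S,4S,6S)-2-{[tert-butyl(dimethyl)silyl]oxy}-4-ethenyl-6-hydroxy-4-methyl-3-(prop-1-en-2-yl)cyclohexyl]propanoate; 26 (2R)-3-{[tert-butyl(dimethyl)silyl]oxy}-2-methylpropanoic acid
Product: 27 tert-butyl (2S)-2-[(1R,2R,3S,4S,6S)-2-{[tert-butyl(dimethyl)silyl]oxy}-6-{[(2R)-3-{[tert-butyl(dimethyl)silyl]oxy}-2-methylpropanoyl]oxy}-4-ethenyl-4-methyl-3-(prop-1-en-2-yl)cyclohexyl]propanoate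
Conditions: DCC, DMAP, CH2Cl2, 0 → 25 °C
Reagents that add atoms: none
Why: Steglich esterification of the equatorial C8 alcohol fixes the side chain before the C6 oxygen is freed, so that the later lactonisation can only involve O6.

Step 16
Reactants: 27 tert-butyl (2S)-2-[(1R,2R,3S,4S,6S)-2-{[tert-butyl(dimethyl)silyl]oxy}-6-{[(2R)-3-{[tert-butyl(dimethyl)silyl]oxy}-2-methylpropanoyl]oxy}-4-ethenyl-4-methyl-3-(prop-1-en-2-yl)cyclohexyl]propanoate
Product: 29 (3S,3aR,4S,6S,7S,7aR)-6-ethenyl-3,6-dimethyl-2-oxo-7-(prop-1-en-2-yl)octahydro-1-benzofuran-4-yl (2R)-3-hydroxy-2-methylpropanoate, via desilylated diol 28 (not isolated)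
Conditions: HF·pyridine, THF, 0 → 25 °C; then TsOH·H2O (cat.), CH2Cl2, 25 °C
Reagents that add atoms: none
Why: fluoride-mediated desilylation frees both hydroxyls, and acid-catalysed intramolecular transesterification of the γ-hydroxy tert-butyl ester should close the trans-fused 6,12-lactone, C6, C7 and C11 keeping the configurations set in steps 1 and 3.

Step 17
Reactants: 29 (3S,3aR,4S,6S,7S,7aR)-6-ethenyl-3,6-dimethyl-2-oxo-7-(prop-1-en-2-yl)octahydro-1-benzofuran-4-yl (2R)-3-hydroxy-2-methylpropanoate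
Product: 30 (3S,3aR,4S,6S,7R,7aR)-6-ethenyl-7-(3-hydroxyprop-1-en-2-yl)-3,6-dimethyl-2-oxooctahydro-1-benzofuran-4-yl (2R)-3-hydroxy-2-methylpropanoate (target)
Conditions: SeO2 (cat.), t-BuOOH, CH2Cl2, 0 → 25 °C
Reagents that add atoms: selenium dioxide, O=[Se]=O; tert-butyl hydroperoxide, CC(C)(C)OO
Why: SeO2 allylic hydroxylation (ene reaction then [2,3]-sigmatropic shift) should oxidise the methyl of the isopropenyl group in preference to the tertiary C5–H, the vinyl group having no allylic hydrogen, and the two ends of the 2-substituted allyl unit give the same product.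

**Compound list**

1 | (4S)-4-benzyl-1,3-oxazolidin-2-one | O=C1OC[C@H](Cc2ccccc2)N1 | starting material
2 | (S)-methylsuccinic anhydride | C[C@H]1CC(=O)OC1=O | starting material
3 | lithium (4S)-4-benzyl-2-oxo-1,3-oxazolidin-3-ide | [Li+].O=C1OC[C@H](Cc2ccccc2)[N-]1 | intermediate
4 | (2S)-4-[(4S)-4-benzyl-2-oxo-1,3-oxazolidin-3-yl]-2-methyl-4-oxobutanoic acid | OC(=O)[C@@H](C)CC(=O)N1[C@@H](Cc2ccccc2)COC1=O | intermediate
5 | tert-butyl (2S)-4-[(4S)-4-benzyl-2-oxo-1,3-oxazolidin-3-yl]-2-methyl-4-oxobutanoate | CC(C)(C)OC(=O)[C@@H](C)CC(=O)N1[C@@H](Cc2ccccc2)COC1=O | intermediate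
6 | acrolein | C=CC=O | starting material
7 | (Z)-dibutylboron enolate of 5 (O–B cis to the C11 arm) | CCCCB(CCCC)O/C(=C\[C@H](C)C(=O)OC(C)(C)C)N1[C@@H](Cc2ccccc2)COC1=O | intermediate
8 | tert-butyl (2S,3S,4R)-3-{[(4S)-4-benzyl-2-oxo-1,3-oxazolidin-3-yl]carbonyl}-4-hydroxy-2-methylhex-5-enoate | C=C[C@@H](O)[C@H]([C@H](C)C(=O)OC(C)(C)C)C(=O)N1[C@@H](Cc2ccccc2)COC1=O | intermediate
9 | tert-butyl (2S,3S,4R)-4-hydroxy-3-[methoxy(methyl)carbamoyl]-2-methylhex-5-enoate | C=C[C@@H](O)[C@H]([C@H](C)C(=O)OC(C)(C)C)C(=O)N(C)OC | intermediate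
10 | tert-butyl (2S,3S,4R)-4-{[tert-butyl(dimethyl)silyl]oxy}-3-[methoxy(methyl)carbamoyl]-2-methylhex-5-enoate | C=C[C@@H](O[Si](C)(C)C(C)(C)C)[C@H]([C@H](C)C(=O)OC(C)(C)C)C(=O)N(C)OC | intermediate
11 | 2-methylallylmagnesium chloride | C=C(C)C[Mg]Cl | starting material
12 | tert-butyl (2S,3S,4R)-4-{[tert-butyl(dimethyl)silyl]oxy}-2-methyl-3-(3-methylbut-3-enoyl)hex-5-enoate | C=C[C@@H](O[Si](C)(C)C(C)(C)C)[C@H]([C@H](C)C(=O)OC(C)(C)C)C(=O)CC(C)=C | intermediate
13 | tert-butyl (2S)-2-[(1S,2R)-2-{[tert-butyl(dimethyl)silyl]oxy}-4-methyl-6-oxocyclohex-3-en-1-yl]propanoate | O=C1CC(C)=C[C@@H](O[Si](C)(C)C(C)(C)C)[C@@H]1[C@H](C)C(=O)OC(C)(C)C | intermediate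
14 | prop-2-yn-1-ol | C#CCO | starting material
15 | (Z)-bromomagnesium alkoxide of 3-(bromomagnesio)-2-methylprop-2-en-1-ol | Br[Mg]/C=C(C)\CO[Mg]Br | intermediate
16 | (2Z)-3-iodo-2-methylprop-2-en-1-ol | I/C=C(C)\CO | intermediate
17 | (2Z)-3-iodo-2-methylprop-2-enal | I/C=C(C)\C=O | intermediate
18 | (1Z)-1-iodo-2-methylbuta-1,3-diene | I/C=C(C)\C=C | intermediate
19 | [(1Z)-2-methylbuta-1,3-dien-1-yl]lithium | [Li]/C=C(C)\C=C | intermediate
20 | lithium carbinolate from 13 and 19 (C8 alkoxide; (Z)-dienyl group cis to the C6 silyl ether, trans to the C7 arm) | [Li+].[O-][C@]1(/C=C(C)\C=C)CC(C)=C[C@@H](O[Si](C)(C)C(C)(C)C)[C@@H]1[C@H](C)C(=O)OC(C)(C)C | intermediate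
21 | potassium C8=C9 enolate of 22 | C=C[C@]1(C)C=C([O-])[C@@H]([C@H](C)C(=O)OC(C)(C)C)[C@H](O[Si](C)(C)C(C)(C)C)[C@H]1C(C)=C.[K+] | intermediate
22 | tert-butyl (2S)-2-[(1S,2R,3S,4S)-2-{[tert-butyl(dimethyl)silyl]oxy}-4-ethenyl-4-methyl-6-oxo-3-(prop-1-en-2-yl)cyclohexyl]propanoate | C=C[C@]1(C)CC(=O)[C@@H]([C@H](C)C(=O)OC(C)(C)C)[C@H](O[Si](C)(C)C(C)(C)C)[C@H]1C(C)=C | intermediate
23 | tert-butyl (2S)-2-[(1R,2R,3S,4S,6S)-2-{[tert-butyl(dimethyl)silyl]oxy}-4-ethenyl-6-hydroxy-4-methyl-3-(prop-1-en-2-yl)cyclohexyl]propanoate (8α-alcohol) | C=C[C@]1(C)C[C@H](O)[C@@H]([C@H](C)C(=O)OC(C)(C)C)[C@H](O[Si](C)(C)C(C)(C)C)[C@H]1C(C)=C | intermediate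
24 | methyl (2R)-3-hydroxy-2-methylpropanoate | COC(=O)[C@H](C)CO | starting material
25 | methyl (2R)-3-{[tert-butyl(dimethyl)silyl]oxy}-2-methylpropanoate | COC(=O)[C@H](C)CO[Si](C)(C)C(C)(C)C | intermediate
26 | (2R)-3-{[tert-butyl(dimethyl)silyl]oxy}-2-methylpropanoic acid | OC(=O)[C@H](C)CO[Si](C)(C)C(C)(C)C | intermediate
27 | tert-butyl (2S)-2-[(1R,2R,3S,4S,6S)-2-{[tert-butyl(dimethyl)silyl]oxy}-6-{[(2R)-3-{[tert-butyl(dimethyl)silyl]oxy}-2-methylpropanoyl]oxy}-4-ethenyl-4-methyl-3-(prop-1-en-2-yl)cyclohexyl]propanoate | C=C[C@]1(C)C[C@H](OC(=O)[C@H](C)CO[Si](C)(C)C(C)(C)C)[C@@H]([C@H](C)C(=O)OC(C)(C)C)[C@H](O[Si](C)(C)C(C)(C)C)[C@H]1C(C)=C | intermediate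
28 | diol from 27 with both silyl groups removed (C6–OH and side-chain OH free, tert-butyl ester intact, configuration unchanged) | C=C[C@]1(C)C[C@H](OC(=O)[C@H](C)CO)[C@@H]([C@H](C)C(=O)OC(C)(C)C)[C@H](O)[C@H]1C(C)=C | intermediate
29 | (3S,3aR,4S,6S,7S,7aR)-6-ethenyl-3,6-dimethyl-2-oxo-7-(prop-1-en-2-yl)octahydro-1-benzofuran-4-yl (2R)-3-hydroxy-2-methylpropanoate | C=C[C@]1(C)C[C@H](OC(=O)[C@H](C)CO)[C@@H]2[C@H](OC(=O)[C@H]2C)[C@H]1C(C)=C | intermediate
30 | (3S,3aR,4S,6S,7R,7aR)-6-ethenyl-7-(3-hydroxyprop-1-en-2-yl)-3,6-dimethyl-2-oxooctahydro-1-benzofuran-4-yl (2R)-3-hydroxy-2-methylpropanoate | C=C[C@]1(C)C[C@H](OC(=O)[C@H](C)CO)[C@@H]2[C@H](OC(=O)[C@H]2C)[C@H]1C(=C)CO | target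

**Step count.** Total: 17 steps. Longest linear sequence: 12 steps (steps 1–7, 11, 12, 15, 16, 17).

**The three steps most likely to fail**

Step 11 (key step). The organolithium may deprotonate the doubly activated C3 methylene instead of adding, after which loss of silanol and aromatisation would consume the ketone. The addition may also take the wrong face if the silyloxy group shields the required one. The potassium alkoxide may fragment rather than rearrange, and the base may epimerise C11. Fallback: setting out from 13, the dienyllithium 19 (from 18) is transmetalated with anhydrous CeCl3 in THF at −78 °C so that addition outruns enolisation, and the tertiary alcohol tert-butyl (2S)-2-[(1S,2R,6S)-2-{[tert-butyl(dimethyl)silyl]oxy}-6-hydroxy-4-methyl-6-[(1Z)-2-methylbuta-1,3-dien-1-yl]cyclohex-3-en-1-yl]propanoate F1 is isolated and freed from its C8 epimer. F1 is then rearranged on its own with KH and 18-crown-6 in THF at 0 → 25 °C, a separate anionic oxy-Cope step without excess soluble base, and the route is rejoined at 22.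

Step 12. The electron-transfer reduction may over-reduce the tert-butyl ester, or the alkoxide formed may attack that ester, and the equatorial selectivity may be incomplete. Fallback: setting out from 22, LiBH(s-Bu)3 in THF at −78 °C should attack from the equatorial side, away from the axial C10 methyl, and give the axial 8β-alcohol tert-butyl (2S)-2-[(1R,2R,3S,4S,6R)-2-{[tert-butyl(dimethyl)silyl]oxy}-4-ethenyl-6-hydroxy-4-methyl-3-(prop-1-en-2-yl)cyclohexyl]propanoate F2. A Mitsunobu esterification of F2 with acid 26 (PPh3, DIAD, toluene) then installs the side chain with inversion at C8 and rejoins the route at 27.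

Step 17. The oxidation may run on to the enal, may attack the tertiary allylic C5–H, or may stall at low conversion. Fallback: setting out from 29, an ene-type chlorination of the isopropenyl group with Ca(OCl)2 and CO2 in CH2Cl2/H2O at 0 °C should give the allylic chloride (3S,3aR,4S,6S,7R,7aR)-7-(3-chloroprop-1-en-2-yl)-6-ethenyl-3,6-dimethyl-2-oxooctahydro-1-benzofuran-4-yl (2R)-3-hydroxy-2-methylpropanoate F3. Displacement with sodium formate in DMF gives the formate (3S,3aR,4S,6S,7R,7aR)-6-ethenyl-7-[3-(formyloxy)prop-1-en-2-yl]-3,6-dimethyl-2-oxooctahydro-1-benzofuran-4-yl (2R)-3-hydroxy-2-methylpropanoate F4; direct and allylic substitution lead to the same product. Methanolysis of F4 with KHCO3 in MeOH at 0 °C rejoins the route at 30.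

**Further compounds**

F1 | step 11 | tert-butyl (2S)-2-[(1S,2R,6S)-2-{[tert-butyl(dimethyl)silyl]oxy}-6-hydroxy-4-methyl-6-[(1Z)-2-methylbuta-1,3-dien-1-yl]cyclohex-3-en-1-yl]propanoate | O[C@]1(/C=C(C)\C=C)CC(C)=C[C@@H](O[Si](C)(C)C(C)(C)C)[C@@H]1[C@H](C)C(=O)OC(C)(C)C
F2 | step 12 | tert-butyl (2S)-2-[(1R,2R,3S,4S,6R)-2-{[tert-butyl(dimethyl)silyl]oxy}-4-ethenyl-6-hydroxy-4-methyl-3-(prop-1-en-2-yl)cyclohexyl]propanoate | C=C[C@]1(C)C[C@@H](O)[C@@H]([C@H](C)C(=O)OC(C)(C)C)[C@H](O[Si](C)(C)C(C)(C)C)[C@H]1C(C)=C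
F3 | step 17 | (3S,3aR,4S,6S,7R,7aR)-7-(3-chloroprop-1-en-2-yl)-6-ethenyl-3,6-dimethyl-2-oxooctahydro-1-benzofuran-4-yl (2R)-3-hydroxy-2-methylpropanoate | C=C[C@]1(C)C[C@H](OC(=O)[C@H](C)CO)[C@@H]2[C@H](OC(=O)[C@H]2C)[C@H]1C(=C)CCl
F4 | step 17 | (3S,3aR,4S,6S,7R,7aR)-6-ethenyl-7-[3-(formyloxy)prop-1-en-2-yl]-3,6-dimethyl-2-oxooctahydro-1-benzofuran-4-yl (2R)-3-hydroxy-2-methylpropanoate | C=C[C@]1(C)C[C@H](OC(=O)[C@H](C)CO)[C@@H]2[C@H](OC(=O)[C@H]2C)[C@H]1C(=C)COC=O
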